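## Structural features

The target is a cyclohexene (numbered here C1 quaternary, C2 and C3 methylene, C4 the methyl-bearing alkene carbon, C5 the alkene CH, C6 the methine) that carries two 7-methoxycoumarin units, both bound through their C8: one directly to C6, the other through an (E)-ethene bridge to C1, which also holds a methyl group. C1 (R) and C6 (R) are adjacent stereocentres; the arene on C6 and the ethenyl arm on C1 are cis, so the arene is trans to the C1 methyl. Fragile points are the two lactones, the C6–H bond (both allylic and benzylic), and the 1,5-diene formed by the ethenyl arm, C1, C6 and the ring alkene, which invites Cope-type reorganisation on strong heating. The real difficulty is the C6–C8 bond: C8 lies between the oxygen-bearing C7 and C8a, and C6 lies next to a quaternary centre, so a late coupling there is unattractive. The cis C1/C6 relationship is the second problem, because an addition to C6 next to a carbon carrying methyl and a slim unsaturated group cannot be trusted to choose one face. The key step exploits the pattern of the benzene ring on C6: oxygen on C7 and C8a, the C6 substituent on C8 between them, carbon on C4a, hydrogen on C5 and C6 of the coumarin. This is a 2,4-dihydroxybenzoate, the folded form of a 3,5-dioxoheptanoate whose C2 becomes C4a, C3 becomes C8a, C4 becomes C8, C5 becomes C7, and whose C7 (an aldehyde masked as a methoxy enone) becomes C5. Such a chain has three six-membered ways to close (C2 to C7, the C3 enol oxygen to C7, the C5 enol oxygen to the ester carbon), not one, and only the first is irreversible; the plan relies on that.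

## Logic of the disconnections

27 to 22 and 25. The bond between the terminus of the ethenyl arm and C8 of the second coumarin is cut. This arene is not congested at the alkene end, and a terminal alkyne in 22 is a latent E-alkenyl metal through syn hydrometalation. One whole coumarin leaves as the simple 25. The forward step must hydroborate the alkyne in preference to the ring alkene and the coumarin C3=C4 bond, and the coupling must spare two lactones.

25 to 24 to 23. The O–methyl and C8–iodine bonds are cut. The free 7-hydroxyl is kept for the iodination because its phenoxide directs the halogen to C8; the forward iodination must not go to C6 or C3.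

22 to 21 to 19. The C–Si bond is cut, then the pyranone ring at C3=C4 and at O1–C2, which returns the lactone to a salicylaldehyde. Keeping the alkyne instead of the ethenyl arm at this stage removes the 1,5-diene, so the hot lactonisation is safe. The forward step must reach the Z cinnamate for ring closure.

19 to 18 to 17 to 16. Only oxidation level and one O–methyl bond change. The carbon that becomes C4 is carried as an ester because the key step needs it as an activating group. The methylation must distinguish two phenols, which the hydrogen bond of the ortho hydroxyl to the ester allows.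

16 to 15. The arene bond C4a–C5 (C2–C7 of the chain) is cut and the benzene ring unravels into an open tricarbonyl chain attached to C6 through an sp3 carbon. The congested aryl–C6 bond is then never made by coupling. The forward step must close through carbon in preference to the two oxygen modes and must leave the ring stereocentres untouched.

15 to 12 and 14; 14 to 13. The chain bond C4–C5, between the branched carbon and the enone carbonyl, is cut. The carbon next to the ring becomes the terminal carbon of a β-keto ester dianion, and the three-carbon masked aldehyde becomes the simple amide 14, made from 13 by one C–N bond. The forward step demands acylation at a hindered carbanion without 1,4-addition to the push–pull alkene.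

12 to 10 to 8 to 6. The chain bond C2–C3 is cut (malonate homologation of an acid), then the C–Si bond, then the alkyne is returned to an aldehyde and the acid to its methyl ester. The order lets the strong base of the silylation meet only a carboxylate. The aldehyde is non-enolisable, so nothing can epimerise.

6 to 4 and 5. The ring bonds C1–C6 and C2–C3 are cut in a [4+2] sense. One step then places the methyl groups, the alkene and the side chain, and sets both stereocentres with the cis relationship (formyl endo). It demands endo selectivity and face selection by a chiral Lewis acid.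

4 to 3 to 1 and 2. The diene is traced to its conjugated isomer (a double-bond shift, no bond cut) and this to an olefination of 1 with 2 at C2=C3. The forward steps demand E geometry and kinetic α-protonation.

## Other disconnections considered

Alternative 1: The cut is made in both pyranone rings at once, at C4–C4a and O1–C2, which leads back to the bis(aryl propargyl ether) A2. Forward, heating A2 would cause on each arene a propargyl Claisen shift to the only free ortho carbon (the future C4a), a hydrogen shift and an oxa-6π electrocyclisation, giving the bis(2H-chromene) A1.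
- In favour: four bonds and two rings form in one metal-free operation, and both arenes are treated alike. The regiochemistry is not in doubt because the other ortho position is the blocked C8. On this point it is the better plan, since the chosen chain has competing oxygen closures.
- Against: A1 has CH2 at both C2 positions, so two oxidations to lactones must follow in a molecule with other allylic and benzylic sites (C3, the C4 methyl, C6–H). The Claisen temperature is applied to the finished 1,5-diene, where Cope reorganisation and retro-[4+2] are open. A2 already contains the C6–aryl bond and both stereocentres, so the step does nothing for the hard part.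
- Comparison: structurally, the chosen plan uses its ring-forming step to create the hindered arene on C6, whereas alternative 1 decorates arenes that must be attached first. Mechanistically it is neutral and pericyclic against basic and ionic. In step count it is shorter after its key step (two oxidations against six steps) but leaves the route to A2 unsolved.

Alternative 2: The cut is at the bond from the ethenyl carbon to C8 of the remote coumarin together with its C8a–O bond. Ketone A3 is traced to the C1 acetic acid A4 and a methoxy-substituted aryne. Forward, the carboxylate of A4 would add to the aryne at the carbon meta to methoxy, and the aryl anion, now ortho to methoxy, would take the acyl group, giving the ortho-hydroxyaryl ketone A3.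
- In favour: no transition metal is needed, and oxygen and carbon arrive together with a regiochemistry set by the methoxy group. Later ortho-formylation of the phenol can go only to C4a. In regiochemical certainty for this arene it equals a cross-coupling, and a twofold late annulation of both arenes would be a symmetric finish.
- Against: it spends the key step on the easy arene (one Suzuki–Miyaura coupling in the chosen plan). A3 has a ketone and a methylene where the E alkene belongs, so reduction and dehydration follow. Both arenes still lack C4a to C2. Protonation of the aryl anion before acyl transfer would give the aryl ester. The hindered C6 arene must already be present in A4.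
- Comparison: both key steps are anionic, but only the chosen one ends in an irreversible aromatisation. The chosen plan is shorter by at least five steps after the key step.

Alternative 3: The cut is at C2–C3 of the cyclohexene. Cyclohexenol A5 is traced to the 2-isopropenylcyclobutanol A6, in which C1, C2, C6 and C5 form the four-membered ring. Forward, the potassium alkoxide of A6 would undergo the alkoxide-accelerated 1,3-shift of a vinylcyclobutane: C2–C5 breaks, C2 joins the isopropenyl terminus, and the C4=C5 alkene appears.
- In favour: C1 and C6 are bystanders of the shift, so their relationship could be set when the cyclobutane is made. The alkene position and the C4 methyl follow from the mechanism, which makes it the equal of the Diels–Alder step of the chosen plan on that count. The oxyanion allows a low temperature.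
- Against: A5 has a hydroxyl on C2 that must be removed, a protected hydroxymethyl on C1 that must become the ethenyl–aryl arm, and an arene without its pyranone ring. The tetrasubstituted cyclobutane is itself a hard target. The alkoxide can also cleave the ring to an open-chain enolate, which loses the stereochemical tie. The C6–aryl bond must again exist beforehand.
- Comparison: the chosen plan makes the carbocycle directly by [4+2] with the same regiochemical guarantee and keeps its key step for the arene. Both are base-induced reorganisations, but the 1,3-shift competes with cleavage. Alternative 3 is the longest of the four.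

Key step: step 9

Assumption: the (S)-configured oxazaborolidinium catalyst of step 3 is taken to direct the diene to the Re face at C2 of the s-trans enal 5, which gives (1R,6S)-6; if the sense is the reverse, the mirror-image catalyst is used and nothing else changes.

Remark: the descriptor of the ring methine changes between 12 (R), 15 (S) and 16 (R), and that of the quaternary carbon between 22 (S) and 27 (R), only because CIP ranks change; the spatial arrangement is constant from 6 to 27.

## Steps

Step 1
Reactants: 1 3-methylbut-2-enal; 2 trimethyl phosphonoacetate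
Product: 3 methyl (2E)-5-methylhexa-2,4-dienoate
Conditions: NaH, THF, 0 °C → rt
Reagents that add atoms: none
Why: Horner–Wadsworth–Emmons olefination of an enal with a stabilised phosphonate anion; the new C2=C3 bond is E under the usual thermodynamic control.

Step 2
Reactants: 3 methyl (2E)-5-methylhexa-2,4-dienoate
Product: 4 methyl (3E)-5-methylhexa-3,5-dienoate
Conditions: LiN(i-Pr)2, THF/DMPU, −78 °C; then AcOH, −78 °C
Reagents that add atoms: none
Why: Deconjugative protonation: the amide base removes a proton from a terminal methyl group to give the extended trienolate, and kinetic protonation at the α-carbon leaves the 3,5-diene; the C3=C4 bond is E because the s-trans chain of 3 persists in the trienolate.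

Step 3
Reactants: 4 methyl (3E)-5-methylhexa-3,5-dienoate; 5 methacrolein (2-methylprop-2-enal)
Product: 6 methyl 2-[(1R,6S)-6-formyl-3,6-dimethylcyclohex-2-en-1-yl]acetate
Conditions: 5 (3 equiv), (S)-1-(2-methylphenyl)-3,3-diphenyltetrahydro-1H,3H-pyrrolo[1,2-c][1,3,2]oxazaborole (20 mol%), Tf2NH (18 mol%), CH2Cl2, −78 °C
Reagents that add atoms: none
Why: Lewis-acid-catalysed Diels–Alder reaction; the 1-alkyl and 3-methyl groups of 4 both send the unsubstituted diene terminus to the β-carbon of 5, which fixes methyl, alkene and side chain on the ring. The formyl group sits endo, which makes it cis to the CH2CO2Me arm, and the chiral boron cation binds the s-trans enal and shields one face so that the diene adds to the Re face at C2 of 5, setting both centres as (1R,6S).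

Step 4
Reactants: 6 methyl 2-[(1R,6S)-6-formyl-3,6-dimethylcyclohex-2-en-1-yl]acetate
Product: 8 2-[(1R,6S)-6-ethynyl-3,6-dimethylcyclohex-2-en-1-yl]acetic acid, via alkynyl methyl ester 7 (not isolated)
Conditions: dimethyl (1-diazo-2-oxopropyl)phosphonate, K2CO3, MeOH, 0 °C → rt; then LiOH, H2O, 40 °C; HCl to pH 3
Reagents that add atoms: dimethyl (1-diazo-2-oxopropyl)phosphonate, CC(=O)C(=[N+]=[N-])P(=O)(OC)OC; lithium hydroxide, [Li+].[OH-]
Why: Ohira–Bestmann homologation: the diazophosphonate anion released by methanolysis adds to the non-enolisable aldehyde and the diazoalkene loses N2 with a 1,2-shift to the alkyne; hydroxide then saponifies the ester in the same flask. Neither stereocentre carries an acidic hydrogen, so both are retained.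

Step 5
Reactants: 8 2-[(1R,6S)-6-ethynyl-3,6-dimethylcyclohex-2-en-1-yl]acetic acid
Product: 10 2-[(1R,6S)-3,6-dimethyl-6-[(triisopropylsilyl)ethynyl]cyclohex-2-en-1-yl]acetic acid, via bis-silylated silyl ester 9 (not isolated)
Conditions: LiN(i-Pr)2 (2.2 equiv), THF, −78 °C; TIPSOTf (2.2 equiv), −78 → 0 °C; then K2CO3, MeOH/H2O, rt; HCl to pH 3
Reagents that add atoms: triisopropylsilyl trifluoromethanesulfonate, CC(C)[Si](OS(=O)(=O)C(F)(F)F)(C(C)C)C(C)C
Why: Two equivalents of amide base give the carboxylate and the acetylide and the silyl triflate caps both; the silyl ester is hydrolysed by aqueous carbonate while the C-silyl alkyne survives. Working on the acid avoids an ester enolate.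

Step 6
Reactants: 10 2-[(1R,6S)-3,6-dimethyl-6-[(triisopropylsilyl)ethynyl]cyclohex-2-en-1-yl]acetic acid
Product: 12 methyl 4-[(1R,6S)-3,6-dimethyl-6-[(triisopropylsilyl)ethynyl]cyclohex-2-en-1-yl]-3-oxobutanoate, via acyl imidazole 11 (not isolated)
Conditions: CDI, THF, rt; then MeO2CCH2CO2K, MgCl2, Et3N, MeCN, rt → 40 °C; 1 M HCl
Reagents that add atoms: potassium 3-methoxy-3-oxopropanoate, COC(=O)CC(=O)[O-].[K+]; 1,1'-carbonyldiimidazole, O=C(n1ccnc1)n1ccnc1 (its imidazolyl group stays only in 11)
Why: Masamune–Brooks homologation: the acyl imidazole acylates the magnesium enolate of the malonate half-ester and the adduct loses CO2 on acidification, giving the β-keto ester under nearly neutral conditions.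

Step 7
Reactants: 13 (2E)-3-methoxyprop-2-enoic acid
Product: 14 (2E)-N,3-dimethoxy-N-methylprop-2-enamide
Conditions: MeNH(OMe)·HCl, EDC·HCl, N-methylmorpholine, CH2Cl2, 0 °C → rt
Reagents that add atoms: N,O-dimethylhydroxylamine hydrochloride, CNOC.Cl
Why: Carbodiimide-mediated amide formation; acylation of the weakly basic hydroxylamine by the activated acid is much faster than its addition to the push–pull alkene, and the E geometry is not touched.

Step 8
Reactants: 12 methyl 4-[(1R,6S)-3,6-dimethyl-6-[(triisopropylsilyl)ethynyl]cyclohex-2-en-1-yl]-3-oxobutanoate; 14 (2E)-N,3-dimethoxy-N-methylprop-2-enamide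
Product: 15 methyl (6E)-4-[(1S,6S)-3,6-dimethyl-6-[(triisopropylsilyl)ethynyl]cyclohex-2-en-1-yl]-7-methoxy-3,5-dioxohept-6-enoate (C4 unspecified; keto–enol mixture)
Conditions: LiN(i-Pr)2 (2.05 equiv), THF, −78 → 0 °C; 14 (1.2 equiv), −78 → −20 °C; AcOH/NaOAc buffer (pH 5)
Reagents that add atoms: none
Why: Claisen-type γ-acylation of a β-keto ester dianion: the second deprotonation occurs at C4, whose carbanion is the most nucleophilic site, and the N-methoxy-N-methylamide holds the tetrahedral chelate until work-up, so the product is not deprotonated at the cost of the dianion. The new centre at C4 is enolisable and of no consequence; 15 is used without delay.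

Step 9
Reactants: 15 methyl (6E)-4-[(1S,6S)-3,6-dimethyl-6-[(triisopropylsilyl)ethynyl]cyclohex-2-en-1-yl]-7-methoxy-3,5-dioxohept-6-enoate
Product: 16 methyl 3-[(1R,6S)-3,6-dimethyl-6-[(triisopropylsilyl)ethynyl]cyclohex-2-en-1-yl]-2,4-dihydroxybenzoate
Conditions: K2CO3 (3 equiv), MeOH, rt → 50 °C; then 1 M HCl
Reagents that add atoms: none
Why: Carbonate in methanol deprotonates 15 first at C4 of the chain, but the tautomeric anion at C2 (between the ester and the C3 ketone) is in equilibrium with it and is the one that closes: C2 adds to C7, the β-carbon of the methoxy enone, in a 6-endo-trig closure that places C2 to C7 in the new ring. Methoxide is then lost by E1cB across C2–C7, and enolisation of the C3 and C5 ketones gives the benzene ring, an irreversible exit. The closest known reaction is the base-induced aldol-type cyclisation and aromatisation of 3,5-dioxo and 3,5,7-trioxo esters to resorcylates, here with a vinylogous ester in place of the terminal ketone. One ring is closed and no stereocentre is formed; the centre at C4 of the chain is destroyed and the two ring centres carry no acidic hydrogen, so they keep their configuration. The selectivity needed is carbon over oxygen closure: the enol oxygen on C3 can add to C7 to give a 4-pyranone, and the enol oxygen on C5 can attack the ester to give a 4-hydroxy-2-pyranone. The 4-pyranone reopens by methoxide addition at its C6 and lactonisation of a methyl ester is slow at this temperature, whereas aromatisation cannot revert, so the system should drain into 16. The triisopropylsilyl alkyne is stable to carbonate in methanol, and methanol as solvent makes transesterification of the methyl ester degenerate.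

Step 10
Reactants: 16 methyl 3-[(1R,6S)-3,6-dimethyl-6-[(triisopropylsilyl)ethynyl]cyclohex-2-en-1-yl]-2,4-dihydroxybenzoate
Product: 17 methyl 3-[(1R,6S)-3,6-dimethyl-6-[(triisopropylsilyl)ethynyl]cyclohex-2-en-1-yl]-2-hydroxy-4-methoxybenzoate
Conditions: MeI (1.1 equiv), K2CO3 (1.2 equiv), acetone, rt
Reagents that add atoms: iodomethane, CI
Why: Williamson O-methylation: the hydroxyl para to the ester is the more acidic and is free, whereas the ortho hydroxyl is held in a hydrogen bond to the ester carbonyl, so one equivalent of MeI should methylate only the former.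

Step 11
Reactants: 17 methyl 3-[(1R,6S)-3,6-dimethyl-6-[(triisopropylsilyl)ethynyl]cyclohex-2-en-1-yl]-2-hydroxy-4-methoxybenzoate
Product: 18 2-(hydroxymethyl)-6-[(1R,6S)-3,6-dimethyl-6-[(triisopropylsilyl)ethynyl]cyclohex-2-en-1-yl]-5-methoxyphenol
Conditions: LiAlH4, THF, 0 °C → rt; aq. potassium sodium tartrate work-up
Reagents that add atoms: none
Why: Hydride reduction of the aryl ester to the benzylic alcohol; the silyl alkyne and the ring alkene are inert to LiAlH4 at this temperature, and the neutral work-up protects the acid-sensitive hydroxybenzyl alcohol.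

Step 12
Reactants: 18 2-(hydroxymethyl)-6-[(1R,6S)-3,6-dimethyl-6-[(triisopropylsilyl)ethynyl]cyclohex-2-en-1-yl]-5-methoxyphenol
Product: 19 3-[(1R,6S)-3,6-dimethyl-6-[(triisopropylsilyl)ethynyl]cyclohex-2-en-1-yl]-2-hydroxy-4-methoxybenzaldehyde
Conditions: MnO2 (15 equiv), CH2Cl2, rt
Reagents that add atoms: none
Why: MnO2 oxidises the benzylic alcohol selectively to the salicylaldehyde and leaves the phenol and the allylic C–H bonds alone.

Step 13
Reactants: 19 3-[(1R,6S)-3,6-dimethyl-6-[(triisopropylsilyl)ethynyl]cyclohex-2-en-1-yl]-2-hydroxy-4-methoxybenzaldehyde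
Product: 21 8-[(1R,6S)-3,6-dimethyl-6-[(triisopropylsilyl)ethynyl]cyclohex-2-en-1-yl]-7-methoxy-2H-chromen-2-one, via ethyl 2-hydroxycinnamate 20 (not isolated)
Conditions: Ph3P=CHCO2Et (1.5 equiv), N,N-diethylaniline, 210 °C
Reagents that add atoms: ethyl (triphenylphosphoranylidene)acetate, CCOC(=O)C=P(c1ccccc1)(c1ccccc1)c1ccccc1
Why: Wittig olefination followed by thermal E to Z isomerisation and lactonisation, the standard coumarin synthesis from 3-substituted 2-hydroxy-4-methoxybenzaldehydes. The alkyne cannot enter a Cope rearrangement with the ring alkene, because that would require a six-membered cyclic allene.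

Step 14
Reactants: 21 8-[(1R,6S)-3,6-dimethyl-6-[(triisopropylsilyl)ethynyl]cyclohex-2-en-1-yl]-7-methoxy-2H-chromen-2-one
Product: 22 8-[(1R,6S)-6-ethynyl-3,6-dimethylcyclohex-2-en-1-yl]-7-methoxy-2H-chromen-2-one
Conditions: TBAF (1.5 equiv), THF, 0 °C → rt
Reagents that add atoms: none
Why: Fluoride cleaves the C(sp)–Si bond; the lactone tolerates fluoride at or below room temperature.

Step 15
Reactants: 23 7-hydroxy-2H-chromen-2-one (7-hydroxycoumarin)
Product: 24 7-hydroxy-8-iodo-2H-chromen-2-one
Conditions: I2, KI, 20% aq. NH3, 0 °C → rt; then acidify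
Reagents that add atoms: iodine, II
Why: Electrophilic iodination of the phenoxide; in aqueous ammonia the 7-oxido group directs iodine to C8, the ortho position between the two oxygens.

Step 16
Reactants: 24 7-hydroxy-8-iodo-2H-chromen-2-one
Product: 25 8-iodo-7-methoxy-2H-chromen-2-one
Conditions: MeI, K2CO3, acetone, reflux
Reagents that add atoms: iodomethane, CI
Why: Williamson O-methylation of the phenol.

Step 17
Reactants: 22 8-[(1R,6S)-6-ethynyl-3,6-dimethylcyclohex-2-en-1-yl]-7-methoxy-2H-chromen-2-one; 25 8-iodo-7-methoxy-2H-chromen-2-one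
Product: 27 8-[(1R,6R)-3,6-dimethyl-6-[(E)-2-(7-methoxy-2-oxo-2H-chromen-8-yl)ethenyl]cyclohex-2-en-1-yl]-7-methoxy-2H-chromen-2-one, via pinacol alkenylboronate 26 (not isolated)
Conditions: HBpin (1.5 equiv), Cp2ZrHCl (10 mol%), Et3N (10 mol%), THF, 60 °C; H2O quench; then 25, Pd(OAc)2 (5 mol%), SPhos (10 mol%), K3PO4 (3 equiv), 1,4-dioxane/H2O, 70 °C; mildly acidic work-up
Reagents that add atoms: pinacolborane, CC1(C)OBOC1(C)C (its boron unit stays only in 26)
Why: Zirconium-hydride-catalysed syn hydroboration puts boron on the unhindered alkyne terminus and gives the E alkenylboronate; water destroys excess borane before the palladium is added. Suzuki–Miyaura coupling through zerovalent palladium keeps the alkene geometry, SPhos copes with the di-ortho-substituted iodide, and the acidic work-up re-closes any lactone opened by phosphate.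

## Compound list

1 | 3-methylbut-2-enal | CC(C)=CC=O | starting material
2 | trimethyl phosphonoacetate | COC(=O)CP(=O)(OC)OC | starting material
3 | methyl (2E)-5-methylhexa-2,4-dienoate | COC(=O)/C=C/C=C(C)C | intermediate
4 | methyl (3E)-5-methylhexa-3,5-dienoate | COC(=O)C/C=C/C(C)=C | intermediate
5 | methacrolein (2-methylprop-2-enal) | CC(=C)C=O | starting material
6 | methyl 2-[(1R,6S)-6-formyl-3,6-dimethylcyclohex-2-en-1-yl]acetate | O=C[C@@]1(C)CCC(C)=C[C@H]1CC(=O)OC | intermediate
7 | methyl 2-[(1R,6S)-6-ethynyl-3,6-dimethylcyclohex-2-en-1-yl]acetate | C#C[C@@]1(C)CCC(C)=C[C@H]1CC(=O)OC | intermediate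
8 | 2-[(1R,6S)-6-ethynyl-3,6-dimethylcyclohex-2-en-1-yl]acetic acid | C#C[C@@]1(C)CCC(C)=C[C@H]1CC(=O)O | intermediate
9 | triisopropylsilyl 2-[(1R,6S)-3,6-dimethyl-6-[(triisopropylsilyl)ethynyl]cyclohex-2-en-1-yl]acetate | CC(C)[Si](C(C)C)(C(C)C)C#C[C@@]1(C)CCC(C)=C[C@H]1CC(=O)O[Si](C(C)C)(C(C)C)C(C)C | intermediate
10 | 2-[(1R,6S)-3,6-dimethyl-6-[(triisopropylsilyl)ethynyl]cyclohex-2-en-1-yl]acetic acid | CC(C)[Si](C(C)C)(C(C)C)C#C[C@@]1(C)CCC(C)=C[C@H]1CC(=O)O | intermediate
11 | 2-[(1R,6S)-3,6-dimethyl-6-[(triisopropylsilyl)ethynyl]cyclohex-2-en-1-yl]-1-(1H-imidazol-1-yl)ethan-1-one | CC(C)[Si](C(C)C)(C(C)C)C#C[C@@]1(C)CCC(C)=C[C@H]1CC(=O)n1ccnc1 | intermediate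
12 | methyl 4-[(1R,6S)-3,6-dimethyl-6-[(triisopropylsilyl)ethynyl]cyclohex-2-en-1-yl]-3-oxobutanoate | CC(C)[Si](C(C)C)(C(C)C)C#C[C@@]1(C)CCC(C)=C[C@H]1CC(=O)CC(=O)OC | intermediate
13 | (2E)-3-methoxyprop-2-enoic acid | CO/C=C/C(=O)O | starting material
14 | (2E)-N,3-dimethoxy-N-methylprop-2-enamide | CO/C=C/C(=O)N(C)OC | intermediate
15 | methyl (6E)-4-[(1S,6S)-3,6-dimethyl-6-[(triisopropylsilyl)ethynyl]cyclohex-2-en-1-yl]-7-methoxy-3,5-dioxohept-6-enoate (C4 unspecified) | COC(=O)CC(=O)C(C(=O)/C=C/OC)[C@@H]1C=C(C)CC[C@]1(C)C#C[Si](C(C)C)(C(C)C)C(C)C | intermediate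
16 | methyl 3-[(1R,6S)-3,6-dimethyl-6-[(triisopropylsilyl)ethynyl]cyclohex-2-en-1-yl]-2,4-dihydroxybenzoate | COC(=O)c1ccc(O)c([C@@H]2C=C(C)CC[C@]2(C)C#C[Si](C(C)C)(C(C)C)C(C)C)c1O | intermediate
17 | methyl 3-[(1R,6S)-3,6-dimethyl-6-[(triisopropylsilyl)ethynyl]cyclohex-2-en-1-yl]-2-hydroxy-4-methoxybenzoate | COC(=O)c1ccc(OC)c([C@@H]2C=C(C)CC[C@]2(C)C#C[Si](C(C)C)(C(C)C)C(C)C)c1O | intermediate
18 | 2-(hydroxymethyl)-6-[(1R,6S)-3,6-dimethyl-6-[(triisopropylsilyl)ethynyl]cyclohex-2-en-1-yl]-5-methoxyphenol | OCc1ccc(OC)c([C@@H]2C=C(C)CC[C@]2(C)C#C[Si](C(C)C)(C(C)C)C(C)C)c1O | intermediate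
19 | 3-[(1R,6S)-3,6-dimethyl-6-[(triisopropylsilyl)ethynyl]cyclohex-2-en-1-yl]-2-hydroxy-4-methoxybenzaldehyde | O=Cc1ccc(OC)c([C@@H]2C=C(C)CC[C@]2(C)C#C[Si](C(C)C)(C(C)C)C(C)C)c1O | intermediate
20 | ethyl (2E)-3-{3-[(1R,6S)-3,6-dimethyl-6-[(triisopropylsilyl)ethynyl]cyclohex-2-en-1-yl]-2-hydroxy-4-methoxyphenyl}prop-2-enoate | CCOC(=O)/C=C/c1ccc(OC)c([C@@H]2C=C(C)CC[C@]2(C)C#C[Si](C(C)C)(C(C)C)C(C)C)c1O | intermediate
21 | 8-[(1R,6S)-3,6-dimethyl-6-[(triisopropylsilyl)ethynyl]cyclohex-2-en-1-yl]-7-methoxy-2H-chromen-2-one | COc1ccc2ccc(=O)oc2c1[C@@H]1C=C(C)CC[C@]1(C)C#C[Si](C(C)C)(C(C)C)C(C)C | intermediate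
22 | 8-[(1R,6S)-6-ethynyl-3,6-dimethylcyclohex-2-en-1-yl]-7-methoxy-2H-chromen-2-one | COc1ccc2ccc(=O)oc2c1[C@@H]1C=C(C)CC[C@]1(C)C#C | intermediate
23 | 7-hydroxy-2H-chromen-2-one | Oc1ccc2ccc(=O)oc2c1 | starting material
24 | 7-hydroxy-8-iodo-2H-chromen-2-one | Oc1ccc2ccc(=O)oc2c1I | intermediate
25 | 8-iodo-7-methoxy-2H-chromen-2-one | COc1ccc2ccc(=O)oc2c1I | intermediate
26 | 8-[(1R,6R)-3,6-dimethyl-6-[(E)-2-(4,4,5,5-tetramethyl-1,3,2-dioxaborolan-2-yl)ethenyl]cyclohex-2-en-1-yl]-7-methoxy-2H-chromen-2-one | CC1(C)OB(/C=C/[C@@]2(C)CCC(C)=C[C@H]2c2c(OC)ccc3ccc(=O)oc23)OC1(C)C | intermediate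
27 | 8-[(1R,6R)-3,6-dimethyl-6-[(E)-2-(7-methoxy-2-oxo-2H-chromen-8-yl)ethenyl]cyclohex-2-en-1-yl]-7-methoxy-2H-chromen-2-one | COc1ccc2ccc(=O)oc2c1/C=C/[C@@]1(C)CCC(C)=C[C@H]1c1c(OC)ccc2ccc(=O)oc12 | target

## Step count and least certain steps

Total step count: 17. Longest linear sequence: 14 steps (steps 1 to 6, 8 to 14 and 17); step 7 and steps 15 and 16 are side branches.

Step 9 (key step). Closure through oxygen may outrun closure through carbon, and the bulky branch on C4 of the chain may slow the carbon closure so far that the 4-pyranone or the hydroxy-pyranone lactone accumulates, or that the enolised tricarbonyl chain suffers retro-Claisen cleavage by methoxide. Fallback, from 15 back to 16: 15 is closed through oxygen on purpose (PPTS, toluene, 80 °C) to the 4-pyranone methyl 2-{3-[(1R,6S)-3,6-dimethyl-6-[(triisopropylsilyl)ethynyl]cyclohex-2-en-1-yl]-4-oxo-4H-pyran-2-yl}acetate F1. Heating F1 with Mg(OMe)2 in methanol should open the pyranone at C6 by methoxide addition and close the chelated magnesium enolate through carbon, a pyranone-to-resorcylate ring transformation that ends at 16.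

Step 8. Acylation at the hindered terminal carbanion may be slow, so that proton transfer, attack of the dianion at the β-carbon of 14 with loss of methoxide, or O-acylation take over; the labile product may also cyclise during work-up. Fallback, from 12 and 13 back to 15: 12 is silylated twice (Et3N/TMSCl, then LiN(i-Pr)2/TMSCl) to the dienol ether 1-methoxy-1,3-bis(trimethylsilyloxy)-4-[(1S,6S)-3,6-dimethyl-6-[(triisopropylsilyl)ethynyl]cyclohex-2-en-1-yl]buta-1,3-diene F2. 13 is converted with (COCl)2 and catalytic DMF into (2E)-3-methoxyprop-2-enoyl chloride F3. F2 and F3 are combined in CH2Cl2 at −78 → 20 °C (Mukaiyama-type γ-acylation of a bis-silyl dienol ether, with no anionic equilibria), and aqueous work-up returns 15.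

Step 3. Face discrimination or endo preference may be insufficient with this new diene, and the acid may shift the diene into conjugation with its ester. Fallback, from 4 and 5 back to 8: 4 and 5 are joined with the achiral Lewis acid MeAlCl2 (CH2Cl2, −78 °C) to the racemic cis adduct rac-methyl 2-[(1R*,6S*)-6-formyl-3,6-dimethylcyclohex-2-en-1-yl]acetate F4. The conditions of step 4 carry it through the racemic alkynyl ester rac-methyl 2-[(1R*,6S*)-6-ethynyl-3,6-dimethylcyclohex-2-en-1-yl]acetate F5 to the racemic acid rac-2-[(1R*,6S*)-6-ethynyl-3,6-dimethylcyclohex-2-en-1-yl]acetic acid F6. F6 is resolved by crystallisation of its salt with a chiral amine, taken here as 1-phenylethylammonium 2-[(1R,6S)-6-ethynyl-3,6-dimethylcyclohex-2-en-1-yl]acetate F7 (the amine antipode that gives the less soluble salt with the wanted acid is used), and acidification of F7 returns 8.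

Step 13. At 210 °C, thermal degradation of the congested aldehyde or incomplete E to Z isomerisation of the cinnamate may prevent ring closure. Fallback, from 19 back to 21: 19 is heated with ketenylidenetriphenylphosphorane (Ph3P=C=C=O) in toluene at 110 °C. The phenol adds to the ketene to give the ester ylide 2-formyl-5-methoxy-6-[(1R,6S)-3,6-dimethyl-6-[(triisopropylsilyl)ethynyl]cyclohex-2-en-1-yl]phenyl (triphenylphosphoranylidene)acetate F8, whose intramolecular Wittig reaction gives the Z alkene already inside the ring and so leads to 21 at a temperature 100 °C lower.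

Step 17. Borane may reduce the lactone or the excess may borylate the aryl iodide, transmetalation between the two hindered partners may be slow so that protodeboronation wins, and aqueous base may open a lactone with loss of the Z cinnamate geometry. Fallback, from 22 back to 27: palladium-catalysed hydrostannylation of 22 (Bu3SnH, PdCl2(PPh3)2, THF, 0 °C) gives 8-[(1R,6S)-3,6-dimethyl-6-[(E)-2-(tributylstannyl)ethenyl]cyclohex-2-en-1-yl]-7-methoxy-2H-chromen-2-one F9, which is isolated and joined to 25 by a base-free Stille coupling (Pd(PPh3)4, CuI, DMF, 50 °C) to give 27.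

## Further compounds

F1 | step 9 | methyl 2-{3-[(1R,6S)-3,6-dimethyl-6-[(triisopropylsilyl)ethynyl]cyclohex-2-en-1-yl]-4-oxo-4H-pyran-2-yl}acetate | COC(=O)Cc1occc(=O)c1[C@@H]1C=C(C)CC[C@]1(C)C#C[Si](C(C)C)(C(C)C)C(C)C
F2 | step 8 | 1-methoxy-1,3-bis(trimethylsilyloxy)-4-[(1S,6S)-3,6-dimethyl-6-[(triisopropylsilyl)ethynyl]cyclohex-2-en-1-yl]buta-1,3-diene (alkene geometries unspecified) | CC(C)[Si](C(C)C)(C(C)C)C#C[C@@]1(C)CCC(C)=C[C@H]1C=C(O[Si](C)(C)C)C=C(OC)O[Si](C)(C)C
F3 | step 8 | (2E)-3-methoxyprop-2-enoyl chloride | CO/C=C/C(=O)Cl
F4 | step 3 | rac-methyl 2-[(1R*,6S*)-6-formyl-3,6-dimethylcyclohex-2-en-1-yl]acetate (both enantiomers) | O=C[C@@]1(C)CCC(C)=C[C@H]1CC(=O)OC.O=C[C@]1(C)CCC(C)=C[C@@H]1CC(=O)OC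
F5 | step 3 | rac-methyl 2-[(1R*,6S*)-6-ethynyl-3,6-dimethylcyclohex-2-en-1-yl]acetate (both enantiomers) | C#C[C@@]1(C)CCC(C)=C[C@H]1CC(=O)OC.C#C[C@]1(C)CCC(C)=C[C@@H]1CC(=O)OC
F6 | step 3 | rac-2-[(1R*,6S*)-6-ethynyl-3,6-dimethylcyclohex-2-en-1-yl]acetic acid (both enantiomers) | C#C[C@@]1(C)CCC(C)=C[C@H]1CC(=O)O.C#C[C@]1(C)CCC(C)=C[C@@H]1CC(=O)O
F7 | step 3 | 1-phenylethylammonium 2-[(1R,6S)-6-ethynyl-3,6-dimethylcyclohex-2-en-1-yl]acetate (single amine enantiomer, drawn without its configuration) | C#C[C@@]1(C)CCC(C)=C[C@H]1CC(=O)[O-].CC([NH3+])c1ccccc1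
F8 | step 13 | 2-formyl-5-methoxy-6-[(1R,6S)-3,6-dimethyl-6-[(triisopropylsilyl)ethynyl]cyclohex-2-en-1-yl]phenyl (triphenylphosphoranylidene)acetate | O=Cc1ccc(OC)c([C@@H]2C=C(C)CC[C@]2(C)C#C[Si](C(C)C)(C(C)C)C(C)C)c1OC(=O)C=P(c1ccccc1)(c1ccccc1)c1ccccc1
F9 | step 17 | 8-[(1R,6S)-3,6-dimethyl-6-[(E)-2-(tributylstannyl)ethenyl]cyclohex-2-en-1-yl]-7-methoxy-2H-chromen-2-one | CCCC[Sn](CCCC)(CCCC)/C=C/[C@@]1(C)CCC(C)=C[C@H]1c1c(OC)ccc2ccc(=O)oc12
A1 | alternative 1 | 8-[(1R,6R)-6-[(E)-2-(7-methoxy-2H-chromen-8-yl)ethenyl]-3,6-dimethylcyclohex-2-en-1-yl]-7-methoxy-2H-chromene | COc1ccc2C=CCOc2c1/C=C/[C@@]1(C)CCC(C)=C[C@H]1c1c(OC)ccc2C=CCOc12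
A2 | alternative 1 | 1-methoxy-2-[(1R,6R)-6-{(E)-2-[2-methoxy-6-(prop-2-yn-1-yloxy)phenyl]ethenyl}-3,6-dimethylcyclohex-2-en-1-yl]-3-(prop-2-yn-1-yloxy)benzene | COc1cccc(OCC#C)c1/C=C/[C@@]1(C)CCC(C)=C[C@H]1c1c(OC)cccc1OCC#C
A3 | alternative 2 | 1-(2-hydroxy-6-methoxyphenyl)-2-{(1R,2R)-2-[2-methoxy-6-(methoxymethoxy)phenyl]-1,4-dimethylcyclohex-3-en-1-yl}ethan-1-one | COc1cccc(O)c1C(=O)C[C@@]1(C)CCC(C)=C[C@H]1c1c(OC)cccc1OCOC
A4 | alternative 2 | 2-{(1R,2R)-2-[2-methoxy-6-(methoxymethoxy)phenyl]-1,4-dimethylcyclohex-3-en-1-yl}acetic acid | OC(=O)C[C@@]1(C)CCC(C)=C[C@H]1c1c(OC)cccc1OCOC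
A5 | alternative 3 | (2S,3R)-3-[2-methoxy-6-(methoxymethoxy)phenyl]-2-{[(4-methoxyphenyl)methoxy]methyl}-2,5-dimethylcyclohex-4-en-1-ol (carbinol centre unspecified) | COc1ccc(COC[C@@]2(C)C(O)CC(C)=C[C@H]2c2c(OC)cccc2OCOC)cc1
A6 | alternative 3 | 3-[2-methoxy-6-(methoxymethoxy)phenyl]-2-{[(4-methoxyphenyl)methoxy]methyl}-2-methyl-4-(prop-1-en-2-yl)cyclobutan-1-ol (quaternary and aryl-bearing centres arranged as in A5; the other two unspecified) | COc1ccc(COC[C@@]2(C)C(O)C(C(C)=C)[C@H]2c2c(OC)cccc2OCOC)cc1
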